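**Strategy.** The azepinone ring is opened at the C3a–C4 bond, and the C4=C5 alkene beside it is read as the trace of an alkyne: pyrrole C3–H adds across a tethered triple bond. A PtCl2-catalysed 7-endo-dig cycloisomerisation of a linear N-propargyl-4,5-dibromopyrrole-2-carboxamide closes the seven-membered lactam, forms the C3a–C4 bond and installs the C4=C5 double bond at the final oxidation level in one redox-neutral operation. The alkyne terminus carries an imidazo[1,2-a]pyrimidin-3-yl group, a masked 2-aminoimidazole whose donor character steers attack to C4; hydrazine finally excises the pyrimidine carbons as pyrazole. (Core numbering: pyrrole ring N1, C2, C3, C3a, C8a; azepinone ring C3a, C4, C5, C6, N7, C8, C8a.)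

Key step: step 3

Remark: the target has no stereocentre, its C4=C5 alkene lies in the seven-membered ring and can only be cis, and the N–H tautomers of the 2-aminoimidazole interconvert, so the 4- and 5-substituted forms are one compound.

**Step 1**
Reactants: 1 3-bromoimidazo[1,2-a]pyrimidine; 2 prop-2-yn-1-amine (propargylamine)
Product: 3 3-(imidazo[1,2-a]pyrimidin-3-yl)prop-2-yn-1-amine
Conditions: PdCl2(PPh3)2 (5 mol%), CuI (10 mol%), Et3N, DMF, 70 °C, argon
Reagents that add atoms: none
Why: Sonogashira coupling, in which the C3–Br bond adds oxidatively to zerovalent palladium, the copper acetylide of 2 transmetalates and reductive elimination gives the heteroaryl alkyne; 2 is used in excess so that the free primary amine does not have to be protected.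

**Step 2**
Reactants: 3 3-(imidazo[1,2-a]pyrimidin-3-yl)prop-2-yn-1-amine; 4 2,2,2-trichloro-1-(4,5-dibromo-1H-pyrrol-2-yl)ethan-1-one
Product: 5 4,5-dibromo-N-[3-(imidazo[1,2-a]pyrimidin-3-yl)prop-2-yn-1-yl]-1H-pyrrole-2-carboxamide
Conditions: MeCN, 25 °C
Reagents that add atoms: none
Why: Haloform-type aminolysis of a trichloromethyl ketone, in which the primary amine adds to the carbonyl group and the trichloromethyl anion leaves as chloroform, so the amide should form without a coupling reagent, without protection of the pyrrole N–H and without touching the alkyne.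

**Step 3**
Reactants: 5 4,5-dibromo-N-[3-(imidazo[1,2-a]pyrimidin-3-yl)prop-2-yn-1-yl]-1H-pyrrole-2-carboxamide
Product: 6 2,3-dibromo-4-(imidazo[1,2-a]pyrimidin-3-yl)-6,7-dihydro-1H-pyrrolo[2,3-c]azepin-8-one
Conditions: PtCl2 (20 mol%), 1,4-dioxane, 100 °C, argon
Reagents that add atoms: none
Why: PtCl2 binds the alkyne, the donor heteroaryl group (push from N4 through C8a=N1 and C2=C3) lets positive charge build on the alkyne carbon that carries it, and pyrrole C3 attacks this carbon anti to platinum; loss of the C3 proton and protodemetalation of the vinylplatinum species should give the C4=C5 alkene. The closest known reaction type is the platinum- or gold-catalysed intramolecular alkyne hydroarylation of N-(3-arylprop-2-ynyl)pyrrole-2-carboxamides and indole-2-carboxamides to 4-aryl-pyrrolo[2,3-c]azepin-8-ones and azepino[3,4-b]indol-1-ones. The azepinone ring closes in the 7-endo-dig mode through the new C3a–C4 bond. No stereocentre is formed, and the ring alkene can only be cis. The step needs 7-endo closure in preference to 6-exo closure, and attack by carbon in preference to the amide oxygen or the pyrrole nitrogen. The aryl-type donor on the alkyne secures the first; for the second, the two bromine atoms leave C3 as the only free ring carbon, the soft divalent platinum centre favours the carbon nucleophile as in the precedent class, and heating populates the cisoid amide rotamer that the lactam requires.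

**Step 4**
Reactants: 6 2,3-dibromo-4-(imidazo[1,2-a]pyrimidin-3-yl)-6,7-dihydro-1H-pyrrolo[2,3-c]azepin-8-one
Product: 7 stevensine, 4-(2-amino-1H-imidazol-5-yl)-2,3-dibromo-6,7-dihydro-1H-pyrrolo[2,3-c]azepin-8-one
Conditions: N2H4·H2O (10 equiv), EtOH, 80 °C, argon
Reagents that add atoms: none
Why: Hydrazinolysis of an imidazo[1,2-a]pyrimidine (the 2-aminopyrimidine route to 2-aminoimidazoles), in which hydrazine adds to C5 or C7 of the electron-poor pyrimidine ring, the ring opens and the C5–C6–C7 unit leaves as pyrazole, so that bridgehead N4 becomes the imidazole N–H and N8 the exocyclic NH2, while the lactam, the C–Br bonds and the trisubstituted alkene should stay intact under argon.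

**Compound list**
1 | 3-bromoimidazo[1,2-a]pyrimidine | Brc1cnc2ncccn12 | starting material
2 | prop-2-yn-1-amine | C#CCN | starting material
3 | 3-(imidazo[1,2-a]pyrimidin-3-yl)prop-2-yn-1-amine | NCC#Cc1cnc2ncccn12 | intermediate
4 | 2,2,2-trichloro-1-(4,5-dibromo-1H-pyrrol-2-yl)ethan-1-one | O=C(c1cc(Br)c(Br)[nH]1)C(Cl)(Cl)Cl | starting material
5 | 4,5-dibromo-N-[3-(imidazo[1,2-a]pyrimidin-3-yl)prop-2-yn-1-yl]-1H-pyrrole-2-carboxamide | O=C(NCC#Cc1cnc2ncccn12)c1cc(Br)c(Br)[nH]1 | intermediate
6 | 2,3-dibromo-4-(imidazo[1,2-a]pyrimidin-3-yl)-6,7-dihydro-1H-pyrrolo[2,3-c]azepin-8-one | O=C1NCC=C(c2cnc3ncccn23)c2c(Br)c(Br)[nH]c12 | intermediate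
7 | stevensine, 4-(2-amino-1H-imidazol-5-yl)-2,3-dibromo-6,7-dihydro-1H-pyrrolo[2,3-c]azepin-8-one | Nc1ncc(C2=CCNC(=O)c3[nH]c(Br)c(Br)c32)[nH]1 | target

**Total step count:** 4
**Longest linear sequence:** 4 steps (1 → 3 → 5 → 6 → 7)

**Steps most likely to fail**

Step 3 (cycloisomerisation). The catalyst may be held by N1 or N8 of the heterocycle. The amide oxygen may add to the activated alkyne faster than the bromine-deactivated pyrrole carbon, giving an oxazine. Closure may also turn 6-exo. The fallback sets out from 4 and comes back at 7, and makes the same C3a–C4 bond with an aldehyde electrophile. Compound 4 is condensed with 3,3-diethoxypropan-1-amine (MeCN, 25 °C) to N-(3,3-diethoxypropyl)-4,5-dibromo-1H-pyrrole-2-carboxamide F1. In MeSO3H at 25 °C the aldehyde is unmasked and should undergo Friedel–Crafts hydroxyalkylation at pyrrole C3 and dehydration to 2,3-dibromo-6,7-dihydro-1H-pyrrolo[2,3-c]azepin-8-one F2. F2 and 2-aminoimidazole hemisulfate in MeSO3H at 25 °C should give, by protonation at C5 to the azafulvenium ion and attack of the imidazole carbon at C4, racemic 4-(2-amino-1H-imidazol-5-yl)-2,3-dibromo-4,5,6,7-tetrahydro-1H-pyrrolo[2,3-c]azepin-8-one F3. Br2 in CF3CO2H brominates the free imidazole carbon to racemic 4-(2-amino-4-bromo-1H-imidazol-5-yl)-2,3-dibromo-4,5,6,7-tetrahydro-1H-pyrrolo[2,3-c]azepin-8-one F4. Heating F4 in MeSO3H at 90 °C should expel HBr through the exocyclic alkylidene tautomer and deliver 7.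

Step 4 (hydrazinolysis). The neutral, 3-substituted imidazo[1,2-a]pyrimidine may open slowly, and hydrazine, or diimide formed from it by traces of air, may reduce the C4=C5 alkene or remove bromine from the finished skeleton. The fallback sets out from 5 and comes back at 7, and unmasks the heterocycle before the ring is closed. Compound 5 with N2H4·H2O in EtOH at 80 °C should give 4,5-dibromo-N-[3-(2-amino-1H-imidazol-4-yl)prop-2-yn-1-yl]-1H-pyrrole-2-carboxamide F5. F5 is handled as its methanesulfonate salt, whose aminoimidazolium ion does not bind the metal. It is cyclised with PtCl2 (20 mol%) in N,N-dimethylacetamide at 100 °C in the same 7-endo-dig mode to give 7 directly.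

Step 1 (Sonogashira coupling with the free amine). The primary amine may bind copper and palladium and slow the coupling, and oxidative dimerisation of the alkyne may take over at the temperature the bromide needs. The fallback sets out from 1 and comes back at 3. Compound 1 is coupled with tert-butyl prop-2-yn-1-ylcarbamate under the same catalysts to tert-butyl [3-(imidazo[1,2-a]pyrimidin-3-yl)prop-2-yn-1-yl]carbamate F6. CF3CO2H in CH2Cl2 at 25 °C, followed by basic work-up, removes the carbamate and gives 3.

**Further compounds**
F1 | step 3 | N-(3,3-diethoxypropyl)-4,5-dibromo-1H-pyrrole-2-carboxamide | CCOC(CCNC(=O)c1cc(Br)c(Br)[nH]1)OCC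
F2 | step 3 | 2,3-dibromo-6,7-dihydro-1H-pyrrolo[2,3-c]azepin-8-one | O=C1NCC=Cc2c(Br)c(Br)[nH]c12
F3 | step 3 | racemic 4-(2-amino-1H-imidazol-5-yl)-2,3-dibromo-4,5,6,7-tetrahydro-1H-pyrrolo[2,3-c]azepin-8-one | Nc1ncc(C2CCNC(=O)c3[nH]c(Br)c(Br)c32)[nH]1
F4 | step 3 | racemic 4-(2-amino-4-bromo-1H-imidazol-5-yl)-2,3-dibromo-4,5,6,7-tetrahydro-1H-pyrrolo[2,3-c]azepin-8-one | Nc1nc(Br)c(C2CCNC(=O)c3[nH]c(Br)c(Br)c32)[nH]1
F5 | step 4 | 4,5-dibromo-N-[3-(2-amino-1H-imidazol-4-yl)prop-2-yn-1-yl]-1H-pyrrole-2-carboxamide | Nc1ncc(C#CCNC(=O)c2cc(Br)c(Br)[nH]2)[nH]1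
F6 | step 1 | tert-butyl [3-(imidazo[1,2-a]pyrimidin-3-yl)prop-2-yn-1-yl]carbamate | CC(C)(C)OC(=O)NCC#Cc1cnc2ncccn12
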